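## Analysis of the target

- Target 14 is a C7 carbasugar built on one cyclohexene ring. The ring is numbered C1–C6: C1 is the alkene carbon bearing the exocyclic C7H2OBz, C2 is the alkene CH, and then come C3‑OMe, C4‑OH, C5‑OBz and C6‑OH.
- The four stereocentres are contiguous and all R. O3 and O4 are cis on one face (α) and O5 and O6 are cis on the other (β). O4/O5 are therefore trans, and O3/O6 are trans‑1,4 across the alkene.
- The five oxygens comprise a methyl ether, two free secondary hydroxyls, a secondary benzoate and a primary benzoate. Telling them apart is the real problem, not the skeleton, because an undifferentiated polyol is paid for in protecting groups.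
- The benzoates can migrate to neighbouring free hydroxyls under base. C3–O, C6–O and C7–O are all allylic. Every ketone‑ or diene‑level intermediate can aromatise by β‑elimination.
- Two features of this structure are exploited.
- First, O4 lies anti to the cis pair O5/O6, and C1 is para to C4. With an α‑oxygen on C1 and the alkene moved to C2=C3, the ring gains a mirror plane through the midpoints of C5–C6 and C2–C3. C4, C5 and C6 of 14 are thus three quarters of a meso 1,4‑dioxygenated ring.
- Second, the chain O3–C3–C2=C1–C7–O7 is a 1,4‑dioxy‑2‑ene. This is the retron of an SN2′ opening of a C2–C3 epoxide conjugated with an exocyclic C1=C7 alkene.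

## Retrosynthetic reasoning

**14 to 13 (ester bond at O5).** In triol 13 only O5–H and O6–H form a cis‑1,2‑diol. O5 is equatorial, O6 is pseudoaxial beside the C1 substituent, and O4–H is trans to O5–H. A catalyst that binds cis‑diols reversibly and activates the equatorial oxygen can find O5 without protection. Cutting here means O4, O5 and O6 never need separate masks.

**13 to 12 and 11 (masks, then the O3–CH3 bond).** The O5/O6 acetonide and the O4 silyl ether fall in one acidic operation. The methyl group is removed at 11, the only compound of the route in which O3–H is the sole free hydroxyl. Methylating a free O3/O4 cis‑diol would have to favour the pseudoaxial allylic oxygen over the equatorial one, against the normal preference. The forward reaction must be non‑basic, because an O3 alkoxide would invite silyl migration from O4 and attack on the C7 ester.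

**11 to 10 (C7–O7 bond, alkene shift).** The C7–O7 bond is cut, the alkene moves to C1=C7, and O3 is tied back to C2 as an epoxide. In the forward direction a palladium(0)‑catalysed SN2′ opening, driven by epoxide strain, does three things at once:
- it forms the primary benzoate;
- it creates the trisubstituted ring alkene;
- it frees O3–H alone.

The C3–O3 bond is not broken, so its configuration is carried through.

**10 to 9 and 8 (C3–O and C2–O bonds).** O4–H sits next to C3 on the α face, which is the face where O3 is needed. It therefore serves as a directing group for epoxidation before it is silylated. Direction by O4–H and shielding of the β face by the dioxolane point the same way.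

**8 to 7 (C1=C7).** A one‑carbon carbonyl olefination. This cut shows that C7 is the only carbon that has to be added to a C6 ring.

**7 to 6 and 5 (key disconnection).** The C1 ketone and O4–H of 7 are joined back through an O–O bond to the meso endoperoxide 6. Compound 6 in turn falls apart into achiral diene 5 and the two oxygen atoms. In the forward direction a [4+2] photooxygenation sets C1–O and C4–O together, anti to O5/O6. A chiral base then removes one of the two enantiotopic bridgehead hydrogens. The precursor is achiral and carries only a cis‑diol. The product is a single enantiomer with three target stereocentres and six differentiated ring carbons.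

**5 to 4, 3, 2 and 1.** The diene is unmasked from a trans‑dibromide and the cis‑diol comes from a syn‑dihydroxylation. Both alkenes of 1 are used, one for each purpose.

## Alternatives that were turned down

Alternative 1: (the textbook one) cut C1=C2 by ring‑closing metathesis.
- D‑Mannose A1 holds the whole stereotetrad. Its C1–C6 map onto C1, C6, C5, C4, C3 and C2 of 14.
- Forward key step: a ruthenium carbene closes octa‑1,7‑diene A2 to 12.
- The closure sets no stereocentre and makes an easy bond, so the cost lies before it.
- The oxygens of A1 must be told apart one at a time: O5 methylated, O4 silylated, O2/O3 tied in an acetal, O6 oxidised away.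
- C1 must become a ketone carrying C7, and both ends need a methylene carbon that is lost again in the closure.
- From structure alone this takes more operations than the route below, nearly all of them protecting‑group or redox changes. It is also the route that would be drawn first.

Alternative 2: cut C5–O and C6–O on a bought ring.
- (−)‑Shikimic acid A3 supplies the ring, C7, the C1=C2 alkene and the correct C3/C4/C5 sense.
- Forward key step: dehydration across C5–C6 to diene ester A4, then osmium‑catalysed syn‑dihydroxylation of C5=C6 on the β face, anti to the O3/O4 acetonide, to give A5.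
- In A5 the oxygens come in two undifferentiated pairs.
- Methylation at O3 would have to select the pseudoaxial allylic oxygen of a cis‑diol against the normal equatorial preference.
- O5/O6 need their own differentiation, and the ester must still be reduced beside base‑labile groups.
- The key step is a routine reagent‑controlled reaction that recreates a centre which was bought and then destroyed, and the count is no lower.

Alternative 3: cut C1–C2 by polarity reversal.
- The stereotetrad is C2‑symmetric, so the two aldehydes of the C2‑symmetric hexodialdose A6 are homotopic.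
- Forward key step: a carbene‑catalysed intramolecular benzoin reaction closes A6 to inosose A7 with no regiochemical question.
- The symmetry that helps the closure hurts afterwards. O3 and O6 carry the same mask although only O3 is to be methylated, and O4/O5 are likewise equivalent.
- C7 is still missing, so a methylenation and an allylic ester transposition are needed.
- The new carbinol centre is destroyed again, and differentiation plus homologation after the closure cost more than the closure wins.

Key step: step 5

Assumption: the sense of induction of the cinchona catalyst on 6 cannot be derived with certainty from structure; the route is written for the pseudoenantiomer that removes C1–H, and the quinine‑derived pseudoenantiomer is taken instead if a trial run shows the opposite sense (the catalyst comes from the parent alkaloid by O‑demethylation and 9‑O‑acetylation and is not counted among the steps).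

## Route

Step 1
Reactants: 1 cyclohexa‑1,4‑diene
Product: 2 rac‑(4R,5R)‑4,5‑dibromocyclohex‑1‑ene (trans‑dibromide)
Conditions: Br2 (1.0 equiv), CH2Cl2, −78 °C
Reagents that add atoms: bromine BrBr
Why: Electrophilic anti addition through a bromonium ion to one of two equivalent isolated alkenes should give the trans‑dibromide; low temperature and slow addition hold back the second addition, and the bromines are placeholders for the later diene.

Step 2
Reactants: 2 rac‑(4R,5R)‑4,5‑dibromocyclohex‑1‑ene
Product: 3 rac‑(1S,2R,4R,5R)‑4,5‑dibromocyclohexane‑1,2‑diol (cis‑diol, trans‑dibromide)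
Conditions: OsO4 (1 mol %), NMO (1.2 equiv), acetone/H2O, rt
Reagents that add atoms: osmium tetroxide (catalytic oxygen carrier) O=[Os](=O)(=O)=O; N‑methylmorpholine N‑oxide C[N+]1([O-])CCOCC1; water O
Why: Catalytic osmium syn‑dihydroxylation with an amine N‑oxide as terminal oxidant sets the cis relation of the future O5/O6; the two alkene faces of C2‑symmetric 2 are homotopic, so one racemic diastereomer should form.

Step 3
Reactants: 3 rac‑(1S,2R,4R,5R)‑4,5‑dibromocyclohexane‑1,2‑diol
Product: 4 acetonide of 3, rac‑trans‑5,6‑dibromo‑cis‑2,2‑dimethylhexahydro‑1,3‑benzodioxole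
Conditions: 2,2‑dimethoxypropane, p‑TsOH (cat.), CH2Cl2, rt
Reagents that add atoms: 2,2‑dimethoxypropane COC(C)(C)OC
Why: Acid‑catalysed transketalisation of a cis‑1,2‑diol to a cis‑fused dioxolane; this ring later shields the β face.

Step 4
Reactants: 4 acetonide of 3
Product: 5 (3aR,7aS)‑2,2‑dimethyl‑3a,7a‑dihydro‑1,3‑benzodioxole (meso; cis‑5,6‑isopropylidenedioxycyclohexa‑1,3‑diene)
Conditions: DBU (3 equiv), toluene, 80 °C; used at once
Reagents that add atoms: none
Why: Twofold E2 dehydrobromination, the second from an allylic bromide, should give the conjugated diene; both C–Br stereocentres vanish, so racemic 4 converges on achiral meso 5, which is used directly because it dimerises slowly by Diels–Alder reaction.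

Step 5
Reactants: 5 (3aR,7aS)‑2,2‑dimethyl‑3a,7a‑dihydro‑1,3‑benzodioxole
Product: 7 (4R,5S,6S)‑4‑hydroxy‑5,6‑(isopropylidenedioxy)cyclohex‑2‑en‑1‑one, via meso endoperoxide 6 (not isolated)
Conditions: O2, tetraphenylporphyrin (0.5 mol %), visible light, CH2Cl2, −20 °C; then Ar purge, 9‑O‑acetylcupreidine (10 mol %), 0 °C → rt
Reagents that add atoms: dioxygen O=O
Why: Sensitised photooxygenation adds singlet oxygen to the s‑cis diene of 5 in a concerted suprafacial [4+2] cycloaddition, which closes a 3,6‑dihydro‑1,2‑dioxine ring as a 2,3‑dioxabicyclo[2.2.2]octene (a ring that is not in the target) and forms the C1–O and C4–O bonds together. The dioxolane shields the β face, so both new C–O bonds are set on the α face, anti to O5/O6, and 6 keeps the mirror plane. The cinchona base then triggers a Kornblum–DeLaMare fragmentation: its quinuclidine nitrogen removes one of the two enantiotopic bridgehead hydrogens in an E2‑like step, the weak O–O bond breaks, the deprotonated carbon becomes the C1 ketone and the other oxygen remains as O4–H. The closest known reaction type is the chiral‑amine‑catalysed enantioselective Kornblum–DeLaMare desymmetrisation of meso bicyclic endoperoxides to γ‑hydroxyenones, and the achiral amine version is routine for oxygenated endoperoxides of this kind. No bond to C4, C5 or C6 is touched in the fragmentation, so their relative configuration comes from the cycloaddition and their absolute configuration (4R,5S,6S), as a group, from the catalyst's choice of C1–H over C4–H. The selectivity needed is between two enantiotopic C–H bonds; it should be secured by the rigid cage, in which the two hydrogens point in opposite directions along the C1···C4 axis, by two‑point binding of the catalyst (6′‑OH hydrogen bond to the peroxide, base at the bridgehead) and by the absence of any other base. In one flask an achiral C6 diene should become a single enantiomer in which every ring carbon has its own role: C1 electrophilic for C7, C2=C3 ready for O3, O4–H free as directing group, O5/O6 masked.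

Step 6
Reactants: 7 (4R,5S,6S)‑4‑hydroxy‑5,6‑(isopropylidenedioxy)cyclohex‑2‑en‑1‑one
Product: 8 dienol, (1R,5R,6S)‑5,6‑(isopropylidenedioxy)‑4‑methylidenecyclohex‑2‑en‑1‑ol (target numbering: C1=C7 exocyclic, C2=C3, O4–H α, O5/O6 β)
Conditions: Ph3PCH3Br (3.0 equiv), KOt‑Bu (2.9 equiv), THF, 0 °C; then 7, −78 → 0 °C
Reagents that add atoms: methyltriphenylphosphonium bromide C[P+](c1ccccc1)(c1ccccc1)c1ccccc1.[Br-]
Why: Wittig methylenation; the non‑stabilised ylide adds 1,2 to the enone, one equivalent is spent on O4–H (restored on work‑up), and no stereocentre is touched.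

Step 7
Reactants: 8 dienol
Product: 9 epoxy alcohol, the 2,3‑α‑epoxide of 8 (epoxide oxygen cis to O4–H, anti to the dioxolane; C1=C7 retained)
Conditions: VO(acac)2 (5 mol %), t‑BuOOH (1.2 equiv, decane), toluene, 0 °C
Reagents that add atoms: tert‑butyl hydroperoxide CC(C)(C)OO
Why: Vanadium‑catalysed hydroxyl‑directed epoxidation; the vanadate ester at O4 delivers oxygen to the adjacent C2=C3 alkene on the α face, which sets C3, while the exocyclic alkene is out of reach. Direction by O4–H and shielding of the β face by the dioxolane are matched.

Step 8
Reactants: 9 epoxy alcohol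
Product: 10 O4‑tert‑butyldimethylsilyl ether of 9
Conditions: TBSOTf (1.1 equiv), 2,6‑lutidine (2 equiv), CH2Cl2, −78 °C
Reagents that add atoms: tert‑butyldimethylsilyl triflate CC(C)(C)[Si](C)(C)OS(=O)(=O)C(F)(F)F
Why: Standard silylation of a hindered secondary alcohol; excess hindered base and low temperature spare the vinyl epoxide, and a Payne shift is impossible because O4 and the epoxide oxygen are cis.

Step 9
Reactants: 10 O4‑TBS vinyl epoxide
Product: 11 [(3R,4R,5R,6R)‑4‑(tert‑butyldimethylsilyloxy)‑3‑hydroxy‑5,6‑(isopropylidenedioxy)cyclohex‑1‑en‑1‑yl]methyl benzoate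
Conditions: BzOH (1.2 equiv), Pd(PPh3)4 (5 mol %), THF, 0 °C → rt
Reagents that add atoms: benzoic acid OC(=O)c1ccccc1
Why: Tsuji–Trost type 1,4‑opening of a vinyl epoxide; strain‑driven ionisation of the C2–O bond gives a C7–C1–C2 π‑allyl complex and an O3 alkoxide that deprotonates the acid, and benzoate attacks the unhindered primary terminus C7. Reversible ionisation of allylic benzoates favours the primary ester with the trisubstituted ring alkene, and the C3–O3 bond is never broken, so C3 stays R.

Step 10
Reactants: 11 allylic alcohol
Product: 12 [(3R,4R,5R,6R)‑4‑(tert‑butyldimethylsilyloxy)‑5,6‑(isopropylidenedioxy)‑3‑methoxycyclohex‑1‑en‑1‑yl]methyl benzoate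
Conditions: MeOTf (3 equiv), 2,6‑di‑tert‑butyl‑4‑methylpyridine (4 equiv), CH2Cl2, 0 °C → rt
Reagents that add atoms: methyl triflate COS(=O)(=O)C(F)(F)F
Why: O‑alkylation of the only free hydroxyl by a strong methylating agent with a non‑nucleophilic proton scavenger; no alkoxide is formed, so silyl migration from O4 and attack on the benzoate should be avoided.

Step 11
Reactants: 12 methyl ether
Product: 13 [(3R,4S,5R,6R)‑4,5,6‑trihydroxy‑3‑methoxycyclohex‑1‑en‑1‑yl]methyl benzoate
Conditions: TFA/H2O (9:1), CH2Cl2, 0 °C → rt
Reagents that add atoms: none
Why: Acidic hydrolysis removes the acetonide and the secondary silyl ether in one operation; the benzoate and the methyl ether are stable to aqueous acid, and the oxygen‑rich ring disfavours allylic ionisation.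

Step 12
Reactants: 13 triol
Product: 14 [(3R,4R,5R,6R)‑5‑benzoyloxy‑4,6‑dihydroxy‑3‑methoxycyclohex‑1‑en‑1‑yl]methyl benzoate (target)
Conditions: BzCl (1.1 equiv), 2‑aminoethyl diphenylborinate (10 mol %), i‑Pr2NEt (1.5 equiv), MeCN, rt
Reagents that add atoms: benzoyl chloride O=C(Cl)c1ccccc1
Why: Borinic‑acid‑catalysed site‑selective acylation; the catalyst forms a tetracoordinate borinate with the only cis‑1,2‑diol (O5/O6), and the equatorial oxygen O5 is acylated. This is the same equatorial/axial cis‑diol motif for which the catalysis is established in pyranosides.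

## Compound list

1 | cyclohexa‑1,4‑diene | C1C=CCC=C1 | starting material
2 | rac‑(4R,5R)‑4,5‑dibromocyclohex‑1‑ene (one enantiomer drawn) | Br[C@@H]1CC=CC[C@H]1Br | intermediate
3 | rac‑(1S,2R,4R,5R)‑4,5‑dibromocyclohexane‑1,2‑diol (one enantiomer drawn) | O[C@H]1C[C@@H](Br)[C@H](Br)C[C@H]1O | intermediate
4 | acetonide of 3 (racemic, one enantiomer drawn) | CC1(C)O[C@H]2C[C@@H](Br)[C@H](Br)C[C@H]2O1 | intermediate
5 | (3aR,7aS)‑2,2‑dimethyl‑3a,7a‑dihydro‑1,3‑benzodioxole (meso) | CC1(C)O[C@H]2C=CC=C[C@H]2O1 | intermediate
6 | meso endoperoxide, 5,6‑(isopropylidenedioxy)‑2,3‑dioxabicyclo[2.2.2]oct‑7‑ene, peroxide bridge anti to the dioxolane | C1=C[C@@H]2OO[C@H]1[C@@H]1OC(C)(C)O[C@@H]12 | intermediate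
7 | (4R,5S,6S)‑4‑hydroxy‑5,6‑(isopropylidenedioxy)cyclohex‑2‑en‑1‑one | O=C1C=C[C@@H](O)[C@@H]2OC(C)(C)O[C@H]12 | intermediate
8 | (1R,5R,6S)‑5,6‑(isopropylidenedioxy)‑4‑methylidenecyclohex‑2‑en‑1‑ol | C=C1C=C[C@@H](O)[C@@H]2OC(C)(C)O[C@H]12 | intermediate
9 | 2,3‑α‑epoxide of 8 (epoxide cis to O4–H) | C=C1[C@H]2O[C@H]2[C@@H](O)[C@@H]3OC(C)(C)O[C@H]13 | intermediate
10 | O4‑TBS ether of 9 | C=C1[C@H]2O[C@H]2[C@@H](O[Si](C)(C)C(C)(C)C)[C@@H]3OC(C)(C)O[C@H]13 | intermediate
11 | [(3R,4R,5R,6R)‑4‑(TBS‑oxy)‑3‑hydroxy‑5,6‑(isopropylidenedioxy)cyclohex‑1‑en‑1‑yl]methyl benzoate | O[C@@H]1C=C(COC(=O)c2ccccc2)[C@H]3OC(C)(C)O[C@H]3[C@@H]1O[Si](C)(C)C(C)(C)C | intermediate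
12 | [(3R,4R,5R,6R)‑4‑(TBS‑oxy)‑5,6‑(isopropylidenedioxy)‑3‑methoxycyclohex‑1‑en‑1‑yl]methyl benzoate | CO[C@@H]1C=C(COC(=O)c2ccccc2)[C@H]3OC(C)(C)O[C@H]3[C@@H]1O[Si](C)(C)C(C)(C)C | intermediate
13 | [(3R,4S,5R,6R)‑4,5,6‑trihydroxy‑3‑methoxycyclohex‑1‑en‑1‑yl]methyl benzoate | CO[C@@H]1C=C(COC(=O)c2ccccc2)[C@@H](O)[C@@H](O)[C@@H]1O | intermediate
14 | [(3R,4R,5R,6R)‑5‑benzoyloxy‑4,6‑dihydroxy‑3‑methoxycyclohex‑1‑en‑1‑yl]methyl benzoate | CO[C@@H]1C=C(COC(=O)c2ccccc2)[C@@H](O)[C@@H](OC(=O)c2ccccc2)[C@@H]1O | target

## Step count and least certain steps

Total step count: 12. Longest linear sequence: 12 steps (1 to 14). Only two protecting groups are used, and both are removed in one operation.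

**Step 5 (key step).**
- The two enantiotopic bridgehead hydrogens may be discriminated poorly, because the dioxolane is an element absent from simple carbocyclic endoperoxides.
- An uncatalysed or adventitious‑base fragmentation may erode the enantiomeric excess.
- Reversible γ‑deprotonation of the product through a symmetric dienediol may racemise it on long exposure.
- The endoperoxide may rearrange thermally.
- Fallback: it sets out from 5 and returns at 7, replacing base desymmetrisation by enzymatic acyl transfer. Photooxygenation as above followed by thiourea reduction should give the meso enediol acetonide F1. A lipase with vinyl acetate acylates one enantiotopic hydroxyl to the monoacetate F2, with enzymes of opposite preference available for either sense. Oxidation of the remaining allylic alcohol (MnO2 or Dess–Martin periodinane) gives the acetoxy enone F3, and mild methanolysis (cat. K2CO3, MeOH, 0 °C) gives 7.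

**Step 6.**
- The basic ylide may enolise the ketone towards C6, with β‑elimination of O5 and aromatisation.
- It may also deprotonate at C4, with isomerisation of the γ‑hydroxyenone.
- Fallback: it sets out from 7 and returns at 8, replacing the ylide by addition/elimination. A weakly basic organocerium reagent (Me3SiCH2Li/CeCl3, THF, −78 °C) adds 1,2 from the α face to give the β‑hydroxysilane diol F4. Peterson elimination (KHMDS, THF, 0 °C) takes place when no carbonyl group is left and gives 8.

**Step 7.**
- The Lewis‑acidic vanadium species may open the newly formed, doubly activated vinyl epoxide.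
- The allylic alcohol may be oxidised to the dienone.
- The exocyclic alkene may be attacked in competition.
- Fallback: it sets out from 7 and returns at 9 without passing through 8, so that no diene meets an electrophilic oxidant. Lithium tert‑butyl peroxide in THF at −20 °C, held by the lithium alkoxide of O4, should add to C3 on the α face and close to the syn epoxy ketone F5. Wittig methylenation of F5 then gives 9.

**Step 9.**
- Ionisation needs palladium on the β face beside the dioxolane, so oxidative addition may be slow.
- This would give room to 1,2‑opening at C2, hydride‑shift isomerisation of the epoxide, or silyl migration from O4 to O3 at the alkoxide stage.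
- Fallback: it sets out from 10 and returns at 11 through a metal‑free halide relay. Opening with LiBr/AcOH in THF under thermodynamic control should give the primary allylic bromide F6. Substitution with caesium benzoate in DMF then gives 11.

**Step 12.**
- Site selectivity between the two equatorial hydroxyls O5–H and O4–H may be poor.
- The benzoyl group may migrate under the amine base.
- Fallback: it sets out from 9 and returns at 14, replacing catalyst control by a mask on O4 that survives acetonide removal.
 - NaH/PMBCl converts 9 into the PMB ether F7.
 - The conditions of steps 9 and 10 give the allylic alcohol F8 and then the methyl ether F9.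
 - Aqueous acetic acid removes only the acetonide and gives the diol F10.
 - In F10 only equatorial O5–H and pseudoaxial, hindered O6–H compete. BzCl/pyridine at −40 °C should give the O5 benzoate F11.
 - Neutral DDQ cleavage gives 14 without acyl migration.

## Further compounds

F1 | step 5 | meso enediol acetonide (O1–H and O4–H α, O5/O6 acetonide β, C2=C3) | O[C@H]1C=C[C@@H](O)[C@@H]2OC(C)(C)O[C@H]12
F2 | step 5 | monoacetate of F1 (acetate on O4, O1–H free) | O[C@H]1C=C[C@@H](OC(C)=O)[C@@H]2OC(C)(C)O[C@H]12
F3 | step 5 | acetoxy enone, O4‑acetate of 7 | O=C1C=C[C@@H](OC(C)=O)[C@@H]2OC(C)(C)O[C@H]12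
F4 | step 6 | β‑hydroxysilane diol (C1: CH2SiMe3 α, OH β) | C[Si](C)(C)C[C@@]1(O)C=C[C@@H](O)[C@@H]2OC(C)(C)O[C@H]12
F5 | step 7 | syn epoxy ketone (2,3‑α‑epoxide of 7) | O=C1[C@H]2O[C@H]2[C@@H](O)[C@@H]3OC(C)(C)O[C@H]13
F6 | step 9 | primary allylic bromide (7‑bromo analogue of 11) | O[C@@H]1C=C(CBr)[C@H]3OC(C)(C)O[C@H]3[C@@H]1O[Si](C)(C)C(C)(C)C
F7 | step 12 | O4‑PMB ether of 9 | C=C1[C@H]2O[C@H]2[C@@H](OCc4ccc(OC)cc4)[C@@H]3OC(C)(C)O[C@H]13
F8 | step 12 | O4‑PMB analogue of 11 | O[C@@H]1C=C(COC(=O)c2ccccc2)[C@H]3OC(C)(C)O[C@H]3[C@@H]1OCc4ccc(OC)cc4
F9 | step 12 | O4‑PMB analogue of 12 | CO[C@@H]1C=C(COC(=O)c2ccccc2)[C@H]3OC(C)(C)O[C@H]3[C@@H]1OCc4ccc(OC)cc4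
F10 | step 12 | O4‑PMB 5,6‑diol | CO[C@@H]1C=C(COC(=O)c2ccccc2)[C@@H](O)[C@@H](O)[C@@H]1OCc4ccc(OC)cc4
F11 | step 12 | O4‑PMB ether of 14 | CO[C@@H]1C=C(COC(=O)c2ccccc2)[C@@H](O)[C@@H](OC(=O)c3ccccc3)[C@@H]1OCc4ccc(OC)cc4
A1 | alternative 1 | D‑mannose (open‑chain form) | O=C[C@@H](O)[C@@H](O)[C@H](O)[C@H](O)CO
A2 | alternative 1 | octa‑1,7‑diene, seco form of 12 | C=C[C@@H](OC)[C@@H](O[Si](C)(C)C(C)(C)C)[C@@H]1OC(C)(C)O[C@@H]1C(=C)COC(=O)c1ccccc1
A3 | alternative 2 | (−)‑shikimic acid | OC(=O)C1=C[C@@H](O)[C@@H](O)[C@H](O)C1
A4 | alternative 2 | methyl 3,4‑O‑isopropylidene‑cyclohexa‑1,5‑diene‑1‑carboxylate | COC(=O)C1=C[C@H]2OC(C)(C)O[C@H]2C=C1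
A5 | alternative 2 | 5,6‑β‑cis‑diol of A4 | COC(=O)C1=C[C@H]2OC(C)(C)O[C@H]2[C@H](O)[C@@H]1O
A6 | alternative 3 | 2,3:4,5‑di‑O‑isopropylidene‑D‑manno‑hexodialdose | O=C[C@H]1OC(C)(C)O[C@H]1[C@@H]1OC(C)(C)O[C@@H]1C=O
A7 | alternative 3 | bis‑acetonide inosose (one carbinol epimer drawn) | O=C1[C@H](O)[C@H]2OC(C)(C)O[C@H]2[C@@H]3OC(C)(C)O[C@H]13
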